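The trap in these flasks was the peak: target topped at 36.0 % in the east run and 36.8 % in the south run, which tempts one to treat it as a fixed yield, yet the asked time of 30 h lies beyond every reading.

| flask | solid substrate | protic impurity | remark | time |
|---|---|---|---|---|
| east | 0.48 M | 0.48 M | run made earlier |  |
| south-west | 0.93 M | 0.48 M | run made earlier |  |
| south | 1.8 M | 0.48 M | run made earlier |  |
| north-east | 1.6 M | 0.46 M | run made earlier |  |
| Saturday's | 1.6 M | 1.00 M |  | 30 h |
| Sunday's | 1.6 M | 0.480 M |  | 30 h |
| Tuesday's | 1.6 M | 0.120 M |  | 30 h |
| Thursday's | 0.50 M | 1.50 M |  | 30 h |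
| Wednesday's | 0.80 M | 0.150 M |  | 30 h |

| run | time / h | target / % | solid substrate / % |
|---|---|---|---|
| east | 1.33 | 13.9 | 8.0 |
| east | 3.00 | 31.8 | 0.4 |
| east | 6.00 | 36.0 | 0.2 |
| east | 15.0 | 30.4 | 0.3 |
| south-west | 1.33 | 7.1 | 52.5 |
| south-west | 3.00 | 21.3 | 17.4 |
| south-west | 6.00 | 36.9 | 0 |
| south-west | 15.0 | 32.1 | 0 |
| south | 4.00 | 15.3 | 46.6 |
| south | 8.00 | 29.6 | 14.7 |
| south | 12.0 | 36.8 | 0 |
| south | 15.0 | 35.2 | 0 |
| north-east | 2.00 | 7.8 | 63.5 |
| north-east | 5.00 | 21.8 | 30.0 |
| north-east | 10.0 | 36.5 | 0 |
| north-east | 15.0 | 35.3 | 0.2 |

(scatter of a reading: 0.5 percentage points)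

- solid substrate is a solid; its amount is given per volume of the solution
- candidate steps: starting material <-> target; starting material <-> isomer of the product; solid substrate <-> starting material; starting material + protic impurity -> quenched substrate
- at the start none of the solid substrate is in solution
- what has only dissolved of solid substrate counts as not reacted

1. the flasks by amount of target, in percent of the solid substrate charged, highest first, at 30 h (Saturday's / Sunday's / Tuesday's / Thursday's / Wednesday's)
2. the amount of target, in percent of the solid substrate charged of the flask you put first, at 30 h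
3. the amount of target, in percent of the solid substrate charged of the flask you put last, at 30 h

I reckoned with two times: θ, the mean moment at which substrate enters solution, and τ, the life of target against quenching by protic impurity. In the east run 8.0 % of the solid remained at 1.33 h, so I took what had gone by then as entering evenly up to that reading and the rest at the midpoint of the next interval, which replaced the feed by an estimated mean, θ = 0.785 h. Between 6.00 h and 15.0 h target then fell at a rate λ = 0.0188 h⁻¹, which I charged to the quench. The gap between that last east reading and the south peak put the mean impurity at c = 0.397 M. So κ = λ/c, the fractional loss of target per hour per unit of impurity, read 0.0474 L mol⁻¹ h⁻¹. With τ = 1/(κc), target follows S·exp(−(t−θ)/τ), and the last east reading gave a ceiling S = 39.7 %.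

For Thursday's I drew impurity as a straight line from its charge down to the charge less the whole solid, a mean of 1.25 M. Then τ = 16.9 h, shorter than the 29.2 h of exposure, and target came to 7.04 %. Holding impurity at its charge instead gave 4.98 %, so the mean was worth 2.1 percentage points.

The forecast gave Tuesday's > Wednesday's > Sunday's > Saturday's > Thursday's, with 33 % and 17 %, holding that target “leaks back through starting material to the isomer”. My order by charged impurity matched it, but for Thursday's I stood 10 points lower.

The flasks gave Tuesday's > Wednesday's > Sunday's > Saturday's > Thursday's, with 38.9 % first and 7.88 % last, under this scheme: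

    starting material ⇌ target (K = 2.10, k = 8.40 × 10⁻⁵ s⁻¹)
    starting material ⇌ isomer of the product (K = 2.00, k = 5.10 × 10⁻⁵ s⁻¹)
    solid substrate ⇌ starting material, rate k3*(cs3 - [starting material]) while solid is left; crystals form when [starting material] > cs3 (solubility = 0.560 M, k = 2.50 × 10⁻⁴ s⁻¹)
    starting material + protic impurity → quenched substrate (k = 7.00 × 10⁻⁵ L mol⁻¹ s⁻¹)

Thursday's still held 73 % of its protic impurity at the end. Its mean from 15.0 h on was 1.14 M, so κ carries 15.5 % to 6.89 %, against 7.88 % found. For Saturday's the mean over the same span was 0.287 M, and κ carries 27.1 % to 22.1 %, where the flask stood at 20.9 %.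

The data were computed with constants of no real substance, noise included.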